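The route rests on opening ring C of the middle, galloylated flavan unit across its O1–C2 and C3–C4 bonds. O1, C8a, C4a and C4 of that unit are then the heterodiene of an ortho-quinone methide whose C4 already carries C8 of the lower epigallocatechin, and C2=C3 is a (Z)-styryl gallate. A chiral-acid-catalysed inverse-demand hetero-Diels–Alder reaction of the quinone methide, released from an ortho-hydroxybenzhydrol, closes ring C and sets C2, C3 and C4 with the gallate ester and the lower 4→8 bond in place. The upper epigallocatechin is then attached at C8 through a flavan-4-yl cation, and hydrogenolysis ends the route.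

Key step: step 8

Remark on names: the target is epigallocatechin-(4β→8)-epigallocatechin 3-O-gallate-(4β→8)-epigallocatechin; the units are called upper, middle and lower unit and carry the usual flavan numbering.
Assumption: which antipode of the chiral phosphoric acid is matched with the lower unit in step 8 cannot be settled on paper; the (R)-antipode is written and the matched antipode is the one to be used.
Remark on descriptors: C4 of the middle unit is R in 15 and S in 16 and 17 without any change in geometry, because substitution at C8 changes the priorities.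

Step 1
Reactants: 1 (−)-epigallocatechin
Product: 2 5,7,3',4',5'-penta-O-benzylepigallocatechin
Conditions: BnBr (5.5 equiv), K2CO3, DMF, 0 °C → rt, argon
Reagents that add atoms: benzyl bromide, BrCc1ccccc1
Why: Williamson etherification in which K2CO3 deprotonates only the five phenols, so the secondary 3-OH stays free and no stereocentre is touched.

Step 2
Reactants: 2 5,7,3',4',5'-penta-O-benzylepigallocatechin
Product: 3 8-bromo-5,7,3',4',5'-penta-O-benzylepigallocatechin
Conditions: NBS (1.0 equiv), CH2Cl2, −78 → 0 °C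
Reagents that add atoms: N-bromosuccinimide, O=C1CCC(=O)N1Br
Why: Electrophilic aromatic bromination, which should go to C8 because it is the most nucleophilic and less hindered ring A carbon of a 5,7-dialkoxyflavan (C6 lies between two benzyloxy groups).

Step 3
Reactants: 3 8-bromo-5,7,3',4',5'-penta-O-benzylepigallocatechin
Product: 4 8-bromo-4β-(2-ethoxyethoxy)-5,7,3',4',5'-penta-O-benzylepigallocatechin
Conditions: DDQ (2 equiv), 2-ethoxyethanol (5 equiv), CH2Cl2, rt
Reagents that add atoms: 2-ethoxyethanol, CCOCCO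
Why: DDQ benzylic oxidation by hydride abstraction at C4 gives the ring-A-stabilised cation, which the alcohol should trap anti to the pseudo-axial 3-OH to give the 4β (3,4-trans) ether; the bromine serves as a cap on C8 for step 9.

Step 4
Reactants: 5 2,4,6-trihydroxybenzaldehyde
Product: 6 2,4-bis(benzyloxy)-6-hydroxybenzaldehyde
Conditions: BnBr (2.1 equiv), K2CO3, DMF, rt
Reagents that add atoms: benzyl bromide, BrCc1ccccc1
Why: Williamson etherification that should stop after the para and one ortho hydroxyl, because the last ortho hydroxyl is tied up in a hydrogen bond to the formyl group.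

Step 5
Reactants: 3 8-bromo-5,7,3',4',5'-penta-O-benzylepigallocatechin; 6 2,4-bis(benzyloxy)-6-hydroxybenzaldehyde
Product: 9 ortho-hydroxybenzhydrol joining ring A of the future middle unit to C8 of the lower unit (both carbinol epimers), via aryllithium lithium alkoxide 7 (not isolated), via sodium phenoxide 8 (not isolated)
Conditions: 3, n-BuLi (2.1 equiv), THF, −78 °C; then 8 (from 6, NaH, THF, 0 °C), −78 → −20 °C; pH 7 buffer
Reagents that add atoms: none
Why: After lithiation of the 3-OH, bromine–lithium exchange at −78 °C outruns any deprotonation and the 8-lithio species should add 1,2 to the formyl group of the phenoxide; the new carbinol centre needs no control because it becomes the sp2 carbon of the quinone methide.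

Step 6
Reactants: 10 3,4,5-tris(benzyloxy)benzaldehyde
Product: 11 5-ethynyl-1,2,3-tris(benzyloxy)benzene
Conditions: Ohira–Bestmann reagent (1.3 equiv), K2CO3 (2 equiv), MeOH–THF, rt
Reagents that add atoms: Ohira–Bestmann reagent (dimethyl (1-diazo-2-oxopropyl)phosphonate), CC(=O)C(=[N+]=[N-])P(=O)(OC)OC
Why: Seyferth–Gilbert homologation of a non-enolisable aryl aldehyde, in which the diazoalkene loses N2 and rearranges to the terminal alkyne.

Step 7
Reactants: 11 5-ethynyl-1,2,3-tris(benzyloxy)benzene; 12 3,4,5-tris(benzyloxy)benzoic acid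
Product: 13 (Z)-2-[3,4,5-tris(benzyloxy)phenyl]ethenyl 3,4,5-tris(benzyloxy)benzoate
Conditions: Ru(methallyl)2(dppb) (2 mol %), PhMe, 65 °C
Reagents that add atoms: none
Why: Ruthenium-catalysed anti-Markovnikov addition of a carboxylic acid to a terminal alkyne, in which the carboxylate adds to the α-carbon of a ruthenium vinylidene and protonolysis should give the kinetic (Z)-enol ester, as known for arylacetylenes and benzoic acids.

Step 8
Reactants: 9 ortho-hydroxybenzhydrol; 13 (Z)-styryl gallate (1.5 equiv)
Product: 15 benzyl-protected epigallocatechin 3-O-gallate-(4β→8)-epigallocatechin, via ortho-quinone methide 14 (not isolated)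
Conditions: (R)-TRIP (10 mol %), 5 Å MS, PhMe, 0 °C → rt
Reagents that add atoms: none
Why: Proposed new method: the chiral phosphoric acid dehydrates 9 to the ortho-quinone methide 14, held as a hydrogen-bonded, partly protonated ion pair, whose O1=C8a–C4a=C4 heterodiene should add across the electron-rich (Z)-alkene of 13 in a concerted but asynchronous inverse-electron-demand hetero-Diels–Alder reaction with C3–C4 bonding ahead of O1–C2 bonding; the closest known reactions are chiral-Brønsted-acid-catalysed [4+2] cycloadditions of benzhydrol-derived ortho-quinone methides with styrenes and enamides, which have not been shown with a β-acyloxystyrene. Ring C of the middle unit is closed in this intermolecular [4+2] mode, and in the stepwise limit by 6-exo-trig capture of the C2 benzylic cation by the C8a phenol. The step needs the aryl group and not the ester oxygen to govern the alkene polarity: the tris(benzyloxy)phenyl ring stabilises positive charge at C2 far better than the cross-conjugated acyloxy group does at C3, so C3 should be the nucleophilic carbon and O1 should end on the benzylic C2 as in flavan formation from styrenes, and since only the C8a hydroxyl is free the 4→8 connectivity is unambiguous. C2 and C3 become cis because the (Z) geometry is carried over suprafacially. C4 becomes trans to C3 because the transition state with the acyloxy group endo and the bulky lower-unit aryl pseudo-axial, turned away from the peri C5 benzyloxy group, holds these two groups antiperiplanar about the forming C3–C4 bond. The absolute sense (2R,3R with a 4β aryl) should be imposed by the catalyst, which is bound at O1 and shields one face of 14, the stereocentres of the lower unit being too remote to decide it.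

Step 9
Reactants: 15 protected epigallocatechin 3-O-gallate-(4β→8)-epigallocatechin; 4 8-bromo-4β-(2-ethoxyethoxy) electrophile (1.1 equiv)
Product: 16 fully protected, 8-bromo-capped trimer
Conditions: TMSOTf (0.5 equiv), CH2Cl2, −78 → −40 °C; Et3N
Reagents that add atoms: none
Why: Lewis-acid ionisation of the 4-alkoxy group gives the flavan-4-yl cation, which should be attacked in a Friedel–Crafts reaction by C8 of ring A of the galloylated unit (the most nucleophilic open position of 15) anti to the pseudo-axial 3-OH to give the 4β bond, while the C8 bromine keeps 4 from condensing with itself.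

Step 10
Reactants: 16 fully protected, 8-bromo-capped trimer
Product: 17 epigallocatechin-(4β→8)-epigallocatechin 3-O-gallate-(4β→8)-epigallocatechin (CNP0278699.1)
Conditions: H2 (1 atm), Pd(OH)2/C, Et3N (1.1 equiv), THF–MeOH–H2O, rt
Reagents that add atoms: none
Why: Catalytic hydrogenolysis should cleave all eighteen benzyl ethers and the aryl C–Br bond while the gallate ester, the interflavan bonds and all stereocentres stay untouched, with Et3N taking up the HBr.

Compound list
1 | (−)-epigallocatechin, (2R,3R)-2-(3,4,5-trihydroxyphenyl)chromane-3,5,7-triol | Oc1cc(O)c2c(c1)O[C@H](c1cc(O)c(O)c(O)c1)[C@H](O)C2 | starting material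
2 | 5,7,3',4',5'-penta-O-benzylepigallocatechin, (2R,3R), 3-OH free | O(Cc9ccccc9)c1cc(OCc9ccccc9)c2c(c1)O[C@H](c1cc(OCc9ccccc9)c(OCc9ccccc9)c(OCc9ccccc9)c1)[C@H](O)C2 | intermediate
3 | 8-bromo-5,7,3',4',5'-penta-O-benzylepigallocatechin | O(Cc9ccccc9)c1cc(OCc9ccccc9)c2c(c1Br)O[C@H](c1cc(OCc9ccccc9)c(OCc9ccccc9)c(OCc9ccccc9)c1)[C@H](O)C2 | intermediate
4 | 8-bromo-4β-(2-ethoxyethoxy)-5,7,3',4',5'-penta-O-benzylepigallocatechin (2,3-cis, 3,4-trans, 3-OH free) | CCOCCO[C@H]1c2c(OCc9ccccc9)cc(OCc9ccccc9)c(Br)c2O[C@H](c2cc(OCc9ccccc9)c(OCc9ccccc9)c(OCc9ccccc9)c2)[C@@H]1O | intermediate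
5 | 2,4,6-trihydroxybenzaldehyde | O=Cc1c(O)cc(O)cc1O | starting material
6 | 2,4-bis(benzyloxy)-6-hydroxybenzaldehyde | O=Cc1c(O)cc(OCc9ccccc9)cc1OCc9ccccc9 | intermediate
7 | 8-lithio derivative of 3 as its lithium 3-alkoxide | O(Cc9ccccc9)c1cc(OCc9ccccc9)c2c(c1[Li])O[C@H](c1cc(OCc9ccccc9)c(OCc9ccccc9)c(OCc9ccccc9)c1)[C@H](O[Li])C2 | intermediate (not isolated)
8 | sodium 3,5-bis(benzyloxy)-2-formylphenoxide | [Na+].[O-]c1cc(OCc9ccccc9)cc(OCc9ccccc9)c1C=O | intermediate (not isolated)
9 | [2,4-bis(benzyloxy)-6-hydroxyphenyl][5,7,3',4',5'-penta-O-benzylepigallocatechin-8-yl]methanol, both epimers at the carbinol carbon | OC(c1c(O)cc(OCc9ccccc9)cc1OCc9ccccc9)c1c(OCc9ccccc9)cc(OCc9ccccc9)c2c1O[C@H](c1cc(OCc9ccccc9)c(OCc9ccccc9)c(OCc9ccccc9)c1)[C@H](O)C2 | intermediate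
10 | 3,4,5-tris(benzyloxy)benzaldehyde | O=Cc1cc(OCc9ccccc9)c(OCc9ccccc9)c(OCc9ccccc9)c1 | starting material
11 | 5-ethynyl-1,2,3-tris(benzyloxy)benzene | C#Cc1cc(OCc9ccccc9)c(OCc9ccccc9)c(OCc9ccccc9)c1 | intermediate
12 | 3,4,5-tris(benzyloxy)benzoic acid | OC(=O)c1cc(OCc9ccccc9)c(OCc9ccccc9)c(OCc9ccccc9)c1 | starting material
13 | (Z)-2-[3,4,5-tris(benzyloxy)phenyl]ethenyl 3,4,5-tris(benzyloxy)benzoate | O=C(O/C=C\c1cc(OCc9ccccc9)c(OCc9ccccc9)c(OCc9ccccc9)c1)c1cc(OCc9ccccc9)c(OCc9ccccc9)c(OCc9ccccc9)c1 | intermediate
14 | ortho-quinone methide: 3,5-bis(benzyloxy)-6-[(penta-O-benzylepigallocatechin-8-yl)methylidene]cyclohexa-2,4-dien-1-one, alkene geometry not fixed | O=C1C=C(OCc9ccccc9)C=C(OCc9ccccc9)C1=Cc1c(OCc9ccccc9)cc(OCc9ccccc9)c2c1O[C@H](c1cc(OCc9ccccc9)c(OCc9ccccc9)c(OCc9ccccc9)c1)[C@H](O)C2 | intermediate (not isolated)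
15 | 5,7,3',4',5'-penta-O-benzyl-3-O-[3,4,5-tris(benzyloxy)benzoyl]epigallocatechin-(4β→8)-5,7,3',4',5'-penta-O-benzylepigallocatechin (new ring 2,3-cis, 3,4-trans) | O=C(O[C@@H]1[C@@H](c2c(OCc9ccccc9)cc(OCc9ccccc9)c3c2O[C@H](c2cc(OCc9ccccc9)c(OCc9ccccc9)c(OCc9ccccc9)c2)[C@H](O)C3)c2c(OCc9ccccc9)cc(OCc9ccccc9)cc2O[C@@H]1c1cc(OCc9ccccc9)c(OCc9ccccc9)c(OCc9ccccc9)c1)c1cc(OCc9ccccc9)c(OCc9ccccc9)c(OCc9ccccc9)c1 | intermediate
16 | 8-bromo-5,7,3',4',5'-penta-O-benzylepigallocatechin-(4β→8)-[5,7,3',4',5'-penta-O-benzyl-3-O-(3,4,5-tris(benzyloxy)benzoyl)epigallocatechin]-(4β→8)-5,7,3',4',5'-penta-O-benzylepigallocatechin | O=C(O[C@@H]1[C@@H](c2c(OCc9ccccc9)cc(OCc9ccccc9)c3c2O[C@H](c2cc(OCc9ccccc9)c(OCc9ccccc9)c(OCc9ccccc9)c2)[C@H](O)C3)c2c(OCc9ccccc9)cc(OCc9ccccc9)c([C@H]3c4c(OCc9ccccc9)cc(OCc9ccccc9)c(Br)c4O[C@H](c4cc(OCc9ccccc9)c(OCc9ccccc9)c(OCc9ccccc9)c4)[C@@H]3O)c2O[C@@H]1c1cc(OCc9ccccc9)c(OCc9ccccc9)c(OCc9ccccc9)c1)c1cc(OCc9ccccc9)c(OCc9ccccc9)c(OCc9ccccc9)c1 | intermediate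
17 | epigallocatechin-(4β→8)-epigallocatechin 3-O-gallate-(4β→8)-epigallocatechin; upper unit (2R,3R,4R), middle unit (2R,3R,4S), lower unit (2R,3R) | O=C(O[C@@H]1[C@@H](c2c(O)cc(O)c3c2O[C@H](c2cc(O)c(O)c(O)c2)[C@H](O)C3)c2c(O)cc(O)c([C@H]3c4c(O)cc(O)cc4O[C@H](c4cc(O)c(O)c(O)c4)[C@@H]3O)c2O[C@@H]1c1cc(O)c(O)c(O)c1)c1cc(O)c(O)c(O)c1 | target

Total step count: 10. Longest linear sequence: 6 steps (steps 1, 2, 5, 8, 9, 10).

Steps most likely to fail

Step 8. The reaction may leave the concerted path: a long-lived C2 cation could rotate or be bridged by the neighbouring acyloxy group, which would erode the 2,3-cis relationship. The ester oxygen could also reverse the regiochemistry. The catalyst may discriminate poorly between the faces of the quinone methide, and the stabilised cation may alkylate electron-rich arenes instead of the alkene. The fallback uses only known flavan-4-yl cation chemistry; it sets out from 2 and 12 and comes back at 15. DDQ oxidation of 2 in the presence of 2-ethoxyethanol should give 4β-(2-ethoxyethoxy)-5,7,3',4',5'-penta-O-benzylepigallocatechin F1. Steglich esterification of its 3-OH with 12 (DCC, DMAP, CH2Cl2) should give the galloylated electrophile F2. Ionisation of F2 with TMSOTf in CH2Cl2 at −78 °C in the presence of an excess of 2 as the C8 nucleophile should then give 15, the 4β bond arising from attack anti to the pseudo-axial 3-acyloxy group.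

Step 5. Addition of a doubly ortho-substituted aryllithium to a doubly ortho-substituted, phenoxide-deactivated aldehyde may be too slow, so that the aryllithium is protonated or rearranges at a benzylic ether on warming. The fallback turns the polarity round; it sets out from 3 (through 7) and comes back at 9. Quenching 7 with DMF should give 8-formyl-5,7,3',4',5'-penta-O-benzylepigallocatechin F3. Commercial 3,5-bis(benzyloxy)phenol (Oc1cc(OCc2ccccc2)cc(OCc2ccccc2)c1) with EtMgBr should give bromomagnesium 3,5-bis(benzyloxy)phenoxide F4. Reaction of F4 in PhMe–CH2Cl2 with F3, whose 3-OH is first converted into its magnesium alkoxide with one more equivalent of EtMgBr, should give 9 by ortho-specific hydroxyalkylation through a six-membered magnesium chelate.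

Step 9. The cation may attack C6 of either unit of 15 instead of C8, and adventitious triflic acid may cleave and scramble the interflavan bond already present. The fallback replaces acid activation by thiophilic activation; it sets out from 4 and comes back at 16. Exchange of the 4-alkoxy group of 4 with benzyl mercaptan (BF3·OEt2, CH2Cl2, −40 °C) should give 8-bromo-4β-(benzylthio)-5,7,3',4',5'-penta-O-benzylepigallocatechin F5. Treatment of F5 and 15 with AgBF4 (silver tetrafluoroborate, monovalent silver) in THF at 0 °C should then give 16 under conditions that leave the existing 4→8 bond alone.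

Further compounds
F1 | step 8 | 4β-(2-ethoxyethoxy)-5,7,3',4',5'-penta-O-benzylepigallocatechin | CCOCCO[C@H]1c2c(OCc9ccccc9)cc(OCc9ccccc9)cc2O[C@H](c2cc(OCc9ccccc9)c(OCc9ccccc9)c(OCc9ccccc9)c2)[C@@H]1O
F2 | step 8 | 4β-(2-ethoxyethoxy)-5,7,3',4',5'-penta-O-benzyl-3-O-[3,4,5-tris(benzyloxy)benzoyl]epigallocatechin | O=C(O[C@@H]1[C@@H](OCCOCC)c2c(OCc9ccccc9)cc(OCc9ccccc9)cc2O[C@@H]1c1cc(OCc9ccccc9)c(OCc9ccccc9)c(OCc9ccccc9)c1)c1cc(OCc9ccccc9)c(OCc9ccccc9)c(OCc9ccccc9)c1
F3 | step 5 | 8-formyl-5,7,3',4',5'-penta-O-benzylepigallocatechin | O(Cc9ccccc9)c1cc(OCc9ccccc9)c2c(c1C=O)O[C@H](c1cc(OCc9ccccc9)c(OCc9ccccc9)c(OCc9ccccc9)c1)[C@H](O)C2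
F4 | step 5 | bromomagnesium 3,5-bis(benzyloxy)phenoxide | Br[Mg]Oc1cc(OCc9ccccc9)cc(OCc9ccccc9)c1
F5 | step 9 | 8-bromo-4β-(benzylthio)-5,7,3',4',5'-penta-O-benzylepigallocatechin | S(Cc9ccccc9)[C@H]1c2c(OCc9ccccc9)cc(OCc9ccccc9)c(Br)c2O[C@H](c2cc(OCc9ccccc9)c(OCc9ccccc9)c(OCc9ccccc9)c2)[C@@H]1O
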